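The constants to read from these runs are a feed and a split.

| flask | solid substrate | remark | time |
|---|---|---|---|
| south-west | 0.043 M | run made earlier |  |
| north-west | 0.096 M | run made earlier |  |
| flask | 0.064 M |  | 25 min |

- south-west (time / min: side product / %, target / %): 2.50: 11.2, 23.0; 5.00: 33.6, 52.7; 8.00: 43.7, 55.4; 15.0: 44.3, 56.1; 30.0: 44.5, 55.6
- north-west (time / min: side product / %, target / %): 2.50: 5.2, 11.2; 8.00: 29.2, 41.4; 15.0: 44.1, 55.6; 20.0: 44.3, 55.1; 30.0: 44.9, 55.5

(standard deviation of a reading: 0.3 percentage points)

* ratio of side product to target at 1.0 min
* ratio of side product to target at 25 min
* which of side product and target there is more of at 25 min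

Take the north-west run first. From 2.50 min to 8.00 min, target plus side product gains 54 percentage points, so you read a feed of 0.00946 M min⁻¹. That is the target plus side product gained per minute while solid remains, and a charge divided by it gives an estimated clearing time.

The south-west run is your second way. From 2.50 min to 5.00 min it gains 52 points, which gives 0.00896 M min⁻¹. That gain falls 2.9 points below what the north-west feed predicts, well beyond a scatter of 0.3 points per reading.

The south-west figure is the one that cheats. At the north-west feed its charge clears in 4.55 min, before its 5.00 min reading, so on this estimate the feed stops inside that window. The north-west charge lasts 10.1 min, past its window.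

By this estimate the flask clears in 6.77 min, well before 25 min. You expect the plateau split at 25 min: the last readings give 0.800 south-west and 0.809 north-west, with target ahead. No reading stands as early as 1.0 min, so you reckon no ratio there.

The forecast gives 0.26 (0.17 to 0.36) at 1.0 min, 0.8 (0.785 to 0.815) at 25 min, and target ahead. Its ground is that “The solid appears to dissolve at a constant rate, independent of loading”. For the flask it puts the end of dissolving near 8 min, later than your 6.77 min.

The flask gives 0.251 and 0.800, with target at 55.6% and side product at 44.4%.

    starting material → intermediate A (k = 0.0500 s⁻¹)
    starting material → intermediate B (k = 0.0400 s⁻¹)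
    intermediate A → target (k = 0.0260 s⁻¹)
    intermediate B → intermediate C (k = 0.0300 s⁻¹)
    intermediate C ⇌ intermediate D (K = 0.150, k = 0.00720 s⁻¹)
    intermediate C → side product (k = 0.0180 s⁻¹)
    solid substrate ⇌ starting material, rate k7*(cs7 - [starting material]) while solid is left; crystals form when [starting material] > cs7 (solubility = 2.10 mM, k = 0.580 s⁻¹)

In the flask at 3.10 min, starting material passes into intermediate A 1.2 times as fast as into intermediate B, a selectivity factor that stands beside the 1.25 of target over side product at 25 min. Half of the flask's dissolving was done by 3.10 min, against 3.38 min from the feed.

For a second flask with 0.26 M charged, the feed gives 27.5 min, later than 25 min, and so an estimated 9.04% undissolved. The computed second flask holds 5.7%, solid or dissolved, at a ratio of 0.768.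

Readings and results are simulated with constants of no real substance, noise included.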